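**Plan**

Ring names: A = benzofuran; B = central 2,3-dihydrobenzofuran (carries the stilbene arm at C5); C = outer 2,3-dihydrobenzofuran, joined through its C4 to C3 of B.
Retrosynthesis cuts, in order: the nine aryl O–CH3 bonds; the aryl–vinyl bond between C5 of B and the ethenyl group on C4 of A (Mizoroki–Heck); the C2–C3 bond of ring B (carbene C–H insertion; the carbene carbon goes back to a ketone made from an aryllithium and an aldehyde); the C2–C3 bond of ring C by the same insertion.
Enabling feature: C3 of ring B is a diarylmethine carbon between the benzo rings of B and C, i.e. the carbon of a diaryl carbene. C2 is an O-bound benzylic carbon bearing the 4-oxygenated phenyl ring, so a hydridic OCH2Ar hydrogen sits 1,5 to that carbene through C3a–C7a–O1 of ring B.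
Forward order: ring C is closed first (insertion, then C2 epimerisation to trans); ring A comes from the same cis-dihydrobenzofuran by dehydrogenation and vinylation; the ring C bromide is lithiated and joined to the ring B aldehyde, and ring B is closed on the derived hydrazone; Heck union and demethylation finish.
Stereochemistry: C3 of ring C (S) and C3 of ring B (R) come from the two enantiomers of a chiral dirhodium tetracarboxylate; both C2 centres are set trans by acid equilibration; the E olefin comes from syn insertion and syn elimination in the Heck step.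

Key step: step 14

Catalyst: Rh2(PTAD)4 (PTAD = (1-adamantyl)(N-phthalimido)acetate) is used as the antipode that gives the (3S) sense in step 6 and as the one that gives the (3R) sense in step 14. The two steps need opposite catalyst enantiomers, to be assigned by a test insertion.

**Route**

Step 1
Reactants: 1 2-bromo-4,6-dimethoxybenzaldehyde
Product: 2 2-bromo-6-hydroxy-4-methoxybenzaldehyde
Conditions: BCl3, CH2Cl2, −78 °C to rt; aq. work-up
Reagents that add atoms: none
Why: Boron trichloride chelates between the formyl oxygen and the ortho methoxy group, so only the ether at C6 should be cleaved (chelation-directed ortho-demethylation) while the para methoxy group and the bromide stay.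

Step 2
Reactants: 2 2-bromo-6-hydroxy-4-methoxybenzaldehyde; 3 4-methoxybenzyl chloride
Product: 4 2-bromo-4-methoxy-6-[(4-methoxyphenyl)methoxy]benzaldehyde
Conditions: K2CO3, n-Bu4NI (cat.), DMF, 60 °C
Reagents that add atoms: none
Why: Williamson ether synthesis on the phenoxide installs the 4-methoxybenzyl group whose CH2 later becomes C2 of ring C.

Step 3
Reactants: 4 2-bromo-4-methoxy-6-[(4-methoxyphenyl)methoxy]benzaldehyde; 5 1-bromo-3,5-dimethoxybenzene
Product: 7 (2-bromo-4-methoxy-6-[(4-methoxyphenyl)methoxy]phenyl)(3,5-dimethoxyphenyl)methanol, via 3,5-dimethoxyphenylmagnesium bromide 6 (not isolated)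
Conditions: 5, Mg, I2 (cat.), THF, reflux; then 4, THF, 0 °C to rt; aq. NH4Cl
Reagents that add atoms: none
Why: Aryl Grignard addition to the non-enolisable aldehyde should be fast even between two ortho substituents, and the aryl bromide of 4 is inert to the Grignard reagent at this temperature; the racemic carbinol centre is removed in step 4.

Step 4
Reactants: 7 (2-bromo-4-methoxy-6-[(4-methoxyphenyl)methoxy]phenyl)(3,5-dimethoxyphenyl)methanol
Product: 8 (2-bromo-4-methoxy-6-[(4-methoxyphenyl)methoxy]phenyl)(3,5-dimethoxyphenyl)methanone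
Conditions: Dess–Martin periodinane, CH2Cl2, rt
Reagents that add atoms: none
Why: Dess–Martin oxidation of a diaryl carbinol to the benzophenone runs under neutral conditions that leave the benzyl ether and the aryl bromide untouched.

Step 5
Reactants: 8 (2-bromo-4-methoxy-6-[(4-methoxyphenyl)methoxy]phenyl)(3,5-dimethoxyphenyl)methanone
Product: 9 hydrazone of ketone 8 (E/Z mixture)
Conditions: N2H4·H2O (excess), AcOH (cat.), n-BuOH, 100 °C, sealed tube
Reagents that add atoms: hydrazine, NN
Why: Acid-catalysed condensation of hydrazine with the diaryl ketone should give the free hydrazone, both geometric isomers leading to the same diazo compound; forcing conditions are chosen because the carbonyl group is flanked by Br and OCH2Ar.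

Step 6
Reactants: 9 hydrazone of ketone 8
Product: 11 (2R,3S)-4-bromo-3-(3,5-dimethoxyphenyl)-6-methoxy-2-(4-methoxyphenyl)-2,3-dihydro-1-benzofuran (cis), via diaryldiazomethane 10 (not isolated)
Conditions: MnO2, CH2Cl2, 0 °C; filter; Rh2(PTAD)4 (1 mol %, antipode giving 3S), CH2Cl2, 0 °C
Reagents that add atoms: none
Why: MnO2 oxidises the hydrazone to the diaryldiazomethane, and the chiral dirhodium tetracarboxylate (divalent rhodium) turns it into a donor/donor carbene that undergoes intramolecular 1,5 C–H insertion into the hydridic OCH2Ar bond, the catalyst fixing C3 as S and the suprafacial, cis-selective collapse fixing C2 as R.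

Step 7
Reactants: 11 (2R,3S)-4-bromo-3-(3,5-dimethoxyphenyl)-6-methoxy-2-(4-methoxyphenyl)-2,3-dihydro-1-benzofuran
Product: 12 (2S,3S)-4-bromo-3-(3,5-dimethoxyphenyl)-6-methoxy-2-(4-methoxyphenyl)-2,3-dihydro-1-benzofuran (trans)
Conditions: CF3CO2H, CH2Cl2, 0 °C to rt, dilute
Reagents that add atoms: none
Why: Acid reversibly ionises the C2–O bond to a 4-methoxybenzyl-type cation and reclosure by the phenol should give the more stable trans isomer (acid-mediated cis-to-trans epimerisation of a 2-aryl-dihydrobenzofuran), so C2 is inverted to S while C3, which is not involved, stays S.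

Step 8
Reactants: 11 (2R,3S)-4-bromo-3-(3,5-dimethoxyphenyl)-6-methoxy-2-(4-methoxyphenyl)-2,3-dihydro-1-benzofuran
Product: 13 4-bromo-3-(3,5-dimethoxyphenyl)-6-methoxy-2-(4-methoxyphenyl)-1-benzofuran
Conditions: DDQ, 1,4-dioxane, 90 °C
Reagents that add atoms: none
Why: DDQ abstracts the hydridic H at C2 (alpha to oxygen and to the anisyl ring) and loss of H3 aromatises the furan ring (DDQ dehydrogenation of a dihydrobenzofuran), so both stereocentres are deliberately erased and material of either C2 configuration serves.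

Step 9
Reactants: 13 4-bromo-3-(3,5-dimethoxyphenyl)-6-methoxy-2-(4-methoxyphenyl)-1-benzofuran; 14 4,4,5,5-tetramethyl-2-vinyl-1,3,2-dioxaborolane
Product: 15 4-ethenyl-3-(3,5-dimethoxyphenyl)-6-methoxy-2-(4-methoxyphenyl)-1-benzofuran
Conditions: Pd(dppf)Cl2 (5 mol %), K2CO3, 1,4-dioxane/H2O, 90 °C
Reagents that add atoms: none
Why: Suzuki–Miyaura coupling of the aryl bromide with the vinylboronate installs the ethenyl group, the wide-bite-angle bisphosphine coping with the neighbouring 3-aryl group.

Step 10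
Reactants: 16 5-bromo-2-hydroxybenzaldehyde; 3 4-methoxybenzyl chloride
Product: 17 5-bromo-2-[(4-methoxyphenyl)methoxy]benzaldehyde
Conditions: K2CO3, n-Bu4NI (cat.), DMF, 60 °C
Reagents that add atoms: none
Why: Williamson ether synthesis places on the ring B phenol the benzyl group whose CH2 becomes C2 of ring B, while the bromide para to oxygen is kept for the Heck union.

Step 11
Reactants: 12 (2S,3S)-4-bromo-3-(3,5-dimethoxyphenyl)-6-methoxy-2-(4-methoxyphenyl)-2,3-dihydro-1-benzofuran; 17 5-bromo-2-[(4-methoxyphenyl)methoxy]benzaldehyde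
Product: 19 {5-bromo-2-[(4-methoxyphenyl)methoxy]phenyl}[(2S,3S)-3-(3,5-dimethoxyphenyl)-6-methoxy-2-(4-methoxyphenyl)-2,3-dihydro-1-benzofuran-4-yl]methanol (both carbinol epimers), via aryllithium 18 (not isolated)
Conditions: n-BuLi, THF, −78 °C; then 17, −78 °C to 0 °C; aq. NH4Cl
Reagents that add atoms: none
Why: Bromine–lithium exchange at −78 °C outruns deprotonation, and the aryllithium should add to the aldehyde faster than it exchanges with the aryl bromide of 17; the carbinol epimers converge in step 12 and the ring C stereocentres are untouched.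

Step 12
Reactants: 19 {5-bromo-2-[(4-methoxyphenyl)methoxy]phenyl}[(2S,3S)-3-(3,5-dimethoxyphenyl)-6-methoxy-2-(4-methoxyphenyl)-2,3-dihydro-1-benzofuran-4-yl]methanol
Product: 20 {5-bromo-2-[(4-methoxyphenyl)methoxy]phenyl}[(2S,3S)-3-(3,5-dimethoxyphenyl)-6-methoxy-2-(4-methoxyphenyl)-2,3-dihydro-1-benzofuran-4-yl]methanone
Conditions: Dess–Martin periodinane, CH2Cl2, rt
Reagents that add atoms: none
Why: Dess–Martin oxidation of the diaryl carbinol gives the diaryl ketone under neutral conditions, so the acid-labile benzylic C2–O bond of ring C and its stereocentres are not disturbed.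

Step 13
Reactants: 20 {5-bromo-2-[(4-methoxyphenyl)methoxy]phenyl}[(2S,3S)-3-(3,5-dimethoxyphenyl)-6-methoxy-2-(4-methoxyphenyl)-2,3-dihydro-1-benzofuran-4-yl]methanone
Product: 21 hydrazone of ketone 20 (E/Z mixture)
Conditions: N2H4·H2O (excess), AcOH (cat.), EtOH, 80 °C
Reagents that add atoms: hydrazine, NN
Why: Condensation of hydrazine with the diaryl ketone, which has one ortho substituent on each ring, gives the oxidation level needed for the diazo compound without touching the ethers, the bromide or ring C.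

Step 14
Reactants: 21 hydrazone of ketone 20
Product: 23 (2S,3R)-5-bromo-3-[(2S,3S)-3-(3,5-dimethoxyphenyl)-6-methoxy-2-(4-methoxyphenyl)-2,3-dihydro-1-benzofuran-4-yl]-2-(4-methoxyphenyl)-2,3-dihydro-1-benzofuran (ring B cis), via diaryldiazomethane 22 (not isolated)
Conditions: MnO2, CH2Cl2, 0 °C; filter; slow addition to Rh2(PTAD)4 (1–2 mol %, antipode giving 3R in ring B), CH2Cl2, −20 to 0 °C
Reagents that add atoms: none
Why: MnO2 dehydrogenates the hydrazone to diaryldiazomethane 22, which loses N2 at the dirhodium tetracarboxylate (divalent rhodium) to give a rhodium-bound diaryl (donor/donor) carbene at the future C3 of ring B, and this carbene takes up the hydridic hydrogen of the OCH2Ar group while the C2–C3 bond forms in one asynchronous, concerted event. The closest known reaction type is the enantioselective intramolecular C–H insertion of donor/donor dirhodium carbenes into benzylic ethers, which gives cis-2,3-diaryl-2,3-dihydrobenzofurans. The dihydrofuran ring of B is the only ring closed, as a five-membered ring by 1,5-insertion through a cyclic transition state made up of the carbene carbon, C3a, C7a, O1 and the CH2 carbon. C3 (R) is set by the chiral catalyst, which selects the face of the carbene and with it one of the two diastereotopic CH2 hydrogens, and C2 (S) follows from the suprafacial collapse that leaves the two aryl groups cis; C2 is inverted in step 15. The step needs site selectivity for this C–H bond over attack of the carbene on the 3,5-dimethoxyphenyl ring of ring C, on methoxy C–H bonds or on a second diazo molecule (azine), and this is secured by the alpha-oxygen, benzylic and para-methoxy activation of the bond, by the five-membered geometry, by the low electrophilicity of a donor/donor carbene and by slow addition of 22 at low temperature. It also needs catalyst control over the two stereocentres of ring C, which lie one ring away from the reacting centres and should modulate but not overturn the sense imposed by the PTAD ligands.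

Step 15
Reactants: 23 (2S,3R)-5-bromo-3-[(2S,3S)-3-(3,5-dimethoxyphenyl)-6-methoxy-2-(4-methoxyphenyl)-2,3-dihydro-1-benzofuran-4-yl]-2-(4-methoxyphenyl)-2,3-dihydro-1-benzofuran
Product: 24 (2R,3R)-5-bromo-3-[(2S,3S)-3-(3,5-dimethoxyphenyl)-6-methoxy-2-(4-methoxyphenyl)-2,3-dihydro-1-benzofuran-4-yl]-2-(4-methoxyphenyl)-2,3-dihydro-1-benzofuran (both rings trans)
Conditions: CF3CO2H, CH2Cl2, −20 to 0 °C, dilute, stopped as soon as 23 is consumed
Reagents that add atoms: none
Why: Reversible ionisation of the C2–O bond of ring B and reclosure by the phenol should invert C2 to the trans (R) configuration while C3 stays R and ring C, already trans, can only return to itself; exposure is kept short so that the five-membered reclosure outruns Friedel–Crafts capture of the cation by the 3,5-dimethoxyphenyl ring or loss of H3.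

Step 16
Reactants: 24 (2R,3R)-5-bromo-3-[(2S,3S)-3-(3,5-dimethoxyphenyl)-6-methoxy-2-(4-methoxyphenyl)-2,3-dihydro-1-benzofuran-4-yl]-2-(4-methoxyphenyl)-2,3-dihydro-1-benzofuran; 15 4-ethenyl-3-(3,5-dimethoxyphenyl)-6-methoxy-2-(4-methoxyphenyl)-1-benzofuran
Product: 25 nonamethyl ether of the target (E olefin)
Conditions: Pd(OAc)2 (10 mol %), P(o-tol)3 (20 mol %), Et3N, DMF, 110 °C
Reagents that add atoms: none
Why: Mizoroki–Heck reaction: oxidative addition of zerovalent palladium to the aryl bromide, syn insertion of the terminal alkene at its unsubstituted carbon and syn beta-hydride elimination should give the E-1,2-diarylethene, and no stereocentre is at risk under the basic conditions.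

Step 17
Reactants: 25 nonamethyl ether of the target
Product: 26 target compound
Conditions: BBr3 (excess), CH2Cl2, −78 °C to rt; then ice/water
Reagents that add atoms: none
Why: BBr3 should cleave all nine aryl methyl ethers (Lewis acid ether cleavage); any reversible opening of the two dihydrofuran rings at C2 returns to the trans isomers already present, and the C3 centres and the E olefin are not part of the reaction.

**Compound list**

1 | 2-bromo-4,6-dimethoxybenzaldehyde | O=Cc1c(Br)cc(OC)cc1OC | starting material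
2 | 2-bromo-6-hydroxy-4-methoxybenzaldehyde | O=Cc1c(Br)cc(OC)cc1O | intermediate
3 | 4-methoxybenzyl chloride | COc1ccc(CCl)cc1 | starting material
4 | 2-bromo-4-methoxy-6-[(4-methoxyphenyl)methoxy]benzaldehyde | O=Cc1c(Br)cc(OC)cc1OCc1ccc(OC)cc1 | intermediate
5 | 1-bromo-3,5-dimethoxybenzene | COc1cc(Br)cc(OC)c1 | starting material
6 | 3,5-dimethoxyphenylmagnesium bromide | COc1cc([Mg]Br)cc(OC)c1 | intermediate
7 | (2-bromo-4-methoxy-6-[(4-methoxyphenyl)methoxy]phenyl)(3,5-dimethoxyphenyl)methanol (racemic) | OC(c1cc(OC)cc(OC)c1)c1c(Br)cc(OC)cc1OCc1ccc(OC)cc1 | intermediate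
8 | (2-bromo-4-methoxy-6-[(4-methoxyphenyl)methoxy]phenyl)(3,5-dimethoxyphenyl)methanone | O=C(c1cc(OC)cc(OC)c1)c1c(Br)cc(OC)cc1OCc1ccc(OC)cc1 | intermediate
9 | hydrazone of ketone 8 (E/Z mixture) | NN=C(c1cc(OC)cc(OC)c1)c1c(Br)cc(OC)cc1OCc1ccc(OC)cc1 | intermediate
10 | (2-bromo-4-methoxy-6-[(4-methoxyphenyl)methoxy]phenyl)(3,5-dimethoxyphenyl)diazomethane | [N-]=[N+]=C(c1cc(OC)cc(OC)c1)c1c(Br)cc(OC)cc1OCc1ccc(OC)cc1 | intermediate
11 | (2R,3S)-4-bromo-3-(3,5-dimethoxyphenyl)-6-methoxy-2-(4-methoxyphenyl)-2,3-dihydro-1-benzofuran (cis) | Brc1cc(OC)cc2c1[C@H](c1cc(OC)cc(OC)c1)[C@H](c1ccc(OC)cc1)O2 | intermediate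
12 | (2S,3S)-4-bromo-3-(3,5-dimethoxyphenyl)-6-methoxy-2-(4-methoxyphenyl)-2,3-dihydro-1-benzofuran (trans) | Brc1cc(OC)cc2c1[C@H](c1cc(OC)cc(OC)c1)[C@@H](c1ccc(OC)cc1)O2 | intermediate
13 | 4-bromo-3-(3,5-dimethoxyphenyl)-6-methoxy-2-(4-methoxyphenyl)-1-benzofuran | Brc1cc(OC)cc2oc(-c3ccc(OC)cc3)c(-c3cc(OC)cc(OC)c3)c12 | intermediate
14 | 4,4,5,5-tetramethyl-2-vinyl-1,3,2-dioxaborolane | C=CB1OC(C)(C)C(C)(C)O1 | starting material
15 | 4-ethenyl-3-(3,5-dimethoxyphenyl)-6-methoxy-2-(4-methoxyphenyl)-1-benzofuran | C=Cc1cc(OC)cc2oc(-c3ccc(OC)cc3)c(-c3cc(OC)cc(OC)c3)c12 | intermediate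
16 | 5-bromo-2-hydroxybenzaldehyde | O=Cc1cc(Br)ccc1O | starting material
17 | 5-bromo-2-[(4-methoxyphenyl)methoxy]benzaldehyde | O=Cc1cc(Br)ccc1OCc1ccc(OC)cc1 | intermediate
18 | [(2S,3S)-3-(3,5-dimethoxyphenyl)-6-methoxy-2-(4-methoxyphenyl)-2,3-dihydro-1-benzofuran-4-yl]lithium | [Li]c1cc(OC)cc2c1[C@H](c1cc(OC)cc(OC)c1)[C@@H](c1ccc(OC)cc1)O2 | intermediate
19 | {5-bromo-2-[(4-methoxyphenyl)methoxy]phenyl}[(2S,3S)-3-(3,5-dimethoxyphenyl)-6-methoxy-2-(4-methoxyphenyl)-2,3-dihydro-1-benzofuran-4-yl]methanol (both carbinol epimers) | OC(c1cc(Br)ccc1OCc1ccc(OC)cc1)c1cc(OC)cc2c1[C@H](c1cc(OC)cc(OC)c1)[C@@H](c1ccc(OC)cc1)O2 | intermediate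
20 | {5-bromo-2-[(4-methoxyphenyl)methoxy]phenyl}[(2S,3S)-3-(3,5-dimethoxyphenyl)-6-methoxy-2-(4-methoxyphenyl)-2,3-dihydro-1-benzofuran-4-yl]methanone | O=C(c1cc(Br)ccc1OCc1ccc(OC)cc1)c1cc(OC)cc2c1[C@H](c1cc(OC)cc(OC)c1)[C@@H](c1ccc(OC)cc1)O2 | intermediate
21 | hydrazone of ketone 20 (E/Z mixture) | NN=C(c1cc(Br)ccc1OCc1ccc(OC)cc1)c1cc(OC)cc2c1[C@H](c1cc(OC)cc(OC)c1)[C@@H](c1ccc(OC)cc1)O2 | intermediate
22 | {5-bromo-2-[(4-methoxyphenyl)methoxy]phenyl}[(2S,3S)-3-(3,5-dimethoxyphenyl)-6-methoxy-2-(4-methoxyphenyl)-2,3-dihydro-1-benzofuran-4-yl]diazomethane | [N-]=[N+]=C(c1cc(Br)ccc1OCc1ccc(OC)cc1)c1cc(OC)cc2c1[C@H](c1cc(OC)cc(OC)c1)[C@@H](c1ccc(OC)cc1)O2 | intermediate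
23 | (2S,3R)-5-bromo-3-[(2S,3S)-3-(3,5-dimethoxyphenyl)-6-methoxy-2-(4-methoxyphenyl)-2,3-dihydro-1-benzofuran-4-yl]-2-(4-methoxyphenyl)-2,3-dihydro-1-benzofuran (ring B cis) | Brc1ccc2c(c1)[C@@H](c1cc(OC)cc3c1[C@H](c1cc(OC)cc(OC)c1)[C@@H](c1ccc(OC)cc1)O3)[C@@H](c1ccc(OC)cc1)O2 | intermediate
24 | (2R,3R)-5-bromo-3-[(2S,3S)-3-(3,5-dimethoxyphenyl)-6-methoxy-2-(4-methoxyphenyl)-2,3-dihydro-1-benzofuran-4-yl]-2-(4-methoxyphenyl)-2,3-dihydro-1-benzofuran (both rings trans) | Brc1ccc2c(c1)[C@@H](c1cc(OC)cc3c1[C@H](c1cc(OC)cc(OC)c1)[C@@H](c1ccc(OC)cc1)O3)[C@H](c1ccc(OC)cc1)O2 | intermediate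
25 | 4-[(E)-2-{(2R,3R)-3-[(2S,3S)-3-(3,5-dimethoxyphenyl)-6-methoxy-2-(4-methoxyphenyl)-2,3-dihydro-1-benzofuran-4-yl]-2-(4-methoxyphenyl)-2,3-dihydro-1-benzofuran-5-yl}ethenyl]-3-(3,5-dimethoxyphenyl)-6-methoxy-2-(4-methoxyphenyl)-1-benzofuran (nonamethyl ether of the target) | COc1ccc(-c2oc3cc(OC)cc(/C=C/c4ccc5c(c4)[C@@H](c4cc(OC)cc6c4[C@H](c4cc(OC)cc(OC)c4)[C@@H](c4ccc(OC)cc4)O6)[C@H](c4ccc(OC)cc4)O5)c3c2-c2cc(OC)cc(OC)c2)cc1 | intermediate
26 | 4-[(E)-2-{(2R,3R)-3-[(2S,3S)-3-(3,5-dihydroxyphenyl)-6-hydroxy-2-(4-hydroxyphenyl)-2,3-dihydro-1-benzofuran-4-yl]-2-(4-hydroxyphenyl)-2,3-dihydro-1-benzofuran-5-yl}ethenyl]-3-(3,5-dihydroxyphenyl)-2-(4-hydroxyphenyl)-1-benzofuran-6-ol | Oc1ccc(-c2oc3cc(O)cc(/C=C/c4ccc5c(c4)[C@@H](c4cc(O)cc6c4[C@H](c4cc(O)cc(O)c4)[C@@H](c4ccc(O)cc4)O6)[C@H](c4ccc(O)cc4)O5)c3c2-c2cc(O)cc(O)c2)cc1 | target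

**Step count and risks**

Total step count: 17. Longest linear sequence: 14 steps (steps 1–7 and 11–17).

The three steps most likely to fail:

Step 14 (key step). The catalyst and the existing ring C stereocentres may be a mismatched pair and erode facial selectivity; the carbene may also be diverted onto the neighbouring 3,5-dimethoxyphenyl ring or into azine formation. The fallback sets out from 12 (with 16) and comes back at 24. 5-Bromo-2-hydroxybenzaldehyde 16 is acylated with Boc2O (DMAP cat., CH2Cl2) to 4-bromo-2-formylphenyl tert-butyl carbonate F1. Aryllithium 18, made from 12 as in step 11, is added to F1 at −78 °C; the alkoxide takes over the Boc group to give the benzylic tert-butyl carbonate phenoxide F2, which on warming with MgBr2·OEt2 loses tert-butyl carbonate to give the ortho-quinone methide F3. This is trapped in the same flask by the ylide made from (4-methoxybenzyl)dimethylsulfonium tetrafluoroborate and LiN(SiMe3)2. Conjugate addition of the ylide carbon to the methide carbon and displacement of dimethyl sulfide by the phenoxide (a [4+1] annulation of an ortho-quinone methide with a sulfur ylide) should give the trans-dihydrobenzofuran 24 directly. C3 of ring B would then be set by approach of the ylide anti to the 3-aryl group of ring C (substrate control, diastereomers separable), with no carbene and no epimerisation step.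

Step 17. During the nine-fold ether cleavage the stilbene may be protonated and captured by the 3,5-dioxygenated ring on C3 of ring A in a seven-membered Friedel–Crafts closure, the ring-opened cation of ring B may be captured likewise, and cleavage may stay incomplete. The fallback sets out from 24 and 13 and comes back at 26; it exchanges the protecting groups before the union, so that the olefin never meets a Lewis acid. BBr3 converts 24 into the pentaphenol bromide F4, and Ac2O/pyridine gives the pentaacetate F5. BBr3 converts 13 into the tetraphenol bromide F6, Ac2O/pyridine gives the tetraacetate F7, and Stille coupling with Bu3SnCH=CH2 and Pd(PPh3)4 (zerovalent palladium) in toluene gives the vinyl tetraacetate F8. Heck coupling of F5 with F8 under the conditions of step 16 should give the nonaacetate F9, and K2CO3 in MeOH at 0 °C releases 26.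

Step 5. Condensation may stall at the carbonyl group flanked by Br and OCH2Ar, and under harsher forcing the hydrazone nitrogen may displace the ortho bromide to give an indazole. The fallback sets out from 4 and comes back at 9; it makes the C=N bond by addition to a nitrile and imine exchange instead. Aldehyde 4 is converted with I2 and aqueous NH3 in THF into 2-bromo-4-methoxy-6-[(4-methoxyphenyl)methoxy]benzonitrile F10. Grignard reagent 6 (from 5) is added in THF/toluene at reflux and the mixture is quenched with methanol to give the N–H ketimine F11. Hydrazine hydrate with catalytic AcOH in EtOH at 60 °C then exchanges NH for N–NH2 to give 9; compounds 7 and 8 are not needed.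

**Further compounds**

F1 | step 14 | 4-bromo-2-formylphenyl tert-butyl carbonate | O=Cc1cc(Br)ccc1OC(=O)OC(C)(C)C
F2 | step 14 | tert-butyl (5-bromo-2-hydroxyphenyl)[(2S,3S)-3-(3,5-dimethoxyphenyl)-6-methoxy-2-(4-methoxyphenyl)-2,3-dihydro-1-benzofuran-4-yl]methyl carbonate (as phenoxide in the flask) | CC(C)(C)OC(=O)OC(c1cc(Br)ccc1O)c1cc(OC)cc2c1[C@H](c1cc(OC)cc(OC)c1)[C@@H](c1ccc(OC)cc1)O2
F3 | step 14 | 4-bromo-6-{[(2S,3S)-3-(3,5-dimethoxyphenyl)-6-methoxy-2-(4-methoxyphenyl)-2,3-dihydro-1-benzofuran-4-yl]methylidene}cyclohexa-2,4-dien-1-one (ortho-quinone methide) | O=C1C=CC(Br)=CC1=Cc1cc(OC)cc2c1[C@H](c1cc(OC)cc(OC)c1)[C@@H](c1ccc(OC)cc1)O2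
F4 | step 17 | pentaphenol corresponding to 24 | Brc1ccc2c(c1)[C@@H](c1cc(O)cc3c1[C@H](c1cc(O)cc(O)c1)[C@@H](c1ccc(O)cc1)O3)[C@H](c1ccc(O)cc1)O2
F5 | step 17 | pentaacetate of F4 | Brc1ccc2c(c1)[C@@H](c1cc(OC(C)=O)cc3c1[C@H](c1cc(OC(C)=O)cc(OC(C)=O)c1)[C@@H](c1ccc(OC(C)=O)cc1)O3)[C@H](c1ccc(OC(C)=O)cc1)O2
F6 | step 17 | 4-bromo-3-(3,5-dihydroxyphenyl)-2-(4-hydroxyphenyl)-1-benzofuran-6-ol | Brc1cc(O)cc2oc(-c3ccc(O)cc3)c(-c3cc(O)cc(O)c3)c12
F7 | step 17 | tetraacetate of F6 | CC(=O)Oc1ccc(-c2oc3cc(OC(C)=O)cc(Br)c3c2-c2cc(OC(C)=O)cc(OC(C)=O)c2)cc1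
F8 | step 17 | 4-ethenyl analogue of F7 (vinyl tetraacetate) | CC(=O)Oc1ccc(-c2oc3cc(OC(C)=O)cc(C=C)c3c2-c2cc(OC(C)=O)cc(OC(C)=O)c2)cc1
F9 | step 17 | nonaacetate of 26 | CC(=O)Oc1ccc(-c2oc3cc(OC(C)=O)cc(/C=C/c4ccc5c(c4)[C@@H](c4cc(OC(C)=O)cc6c4[C@H](c4cc(OC(C)=O)cc(OC(C)=O)c4)[C@@H](c4ccc(OC(C)=O)cc4)O6)[C@H](c4ccc(OC(C)=O)cc4)O5)c3c2-c2cc(OC(C)=O)cc(OC(C)=O)c2)cc1
F10 | step 5 | 2-bromo-4-methoxy-6-[(4-methoxyphenyl)methoxy]benzonitrile | N#Cc1c(Br)cc(OC)cc1OCc1ccc(OC)cc1
F11 | step 5 | (2-bromo-4-methoxy-6-[(4-methoxyphenyl)methoxy]phenyl)(3,5-dimethoxyphenyl)methanimine | N=C(c1cc(OC)cc(OC)c1)c1c(Br)cc(OC)cc1OCc1ccc(OC)cc1
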